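**Retrosynthetic overview**
Numbering: C7 is the CH2O carbon, C1=C2 is the ring alkene (C1 bears C7), and C3–C6 are the four carbinol carbons. Their oxygens all lie on one face, and the benzoates sit on O5 and O7.
Feature used: C1 is the only ring atom that carries a carbon (C7) instead of oxygen, and it lies between carbinol C6 and the CH C2. Cutting out the C1–C7 unit leaves a five-membered ring C2–C3–C4–C5–C6 with a ketone at C6.
Key disconnection: six-membered β-keto ester ⇒ all-cis 5-benzoyloxy-3,4-isopropylidenedioxycyclopentanone + tert-butyl diazoacetate. Bonds C1–C6 and C1–C2 are made and the old C2–C6 bond is given up.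
Endgame: C1=C2 by selenoxide elimination, C6–OH by Luche reduction, C7 by hydride reduction, then O5/O7 benzoylation and acid deprotection. Front end: desymmetrised cyclopentenediol monoacetate, OH-directed syn-dihydroxylation, 3,4-acetonide, O5 benzoate, oxidation at C6.
Ring order: the carbocycle starts as a purchased cyclopentene (ring A), carries a temporary dioxolane (ring B), and is enlarged to the six-membered ring of the target in the key step.

Key step: step 8

Remark: the target SMILES is read as the all-cis (3S,4S,5R,6R) isomer. Target numbering is kept for every intermediate, and α means the face carrying O3–O6 (below the plane when C1→C6 runs clockwise).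

Step 1
Reactants: 1 (1R,4S)-cis-4-acetoxycyclopent-2-en-1-ol
Product: 2 (1S,4R)-4-(tert-butyldimethylsilyloxy)cyclopent-2-en-1-yl acetate
Conditions: TBSCl, imidazole, DMF, 0 °C → rt
Reagents that add atoms: tert-butyldimethylsilyl chloride, CC(C)(C)[Si](C)(C)Cl
Why: Imidazole-promoted silylation caps the only free hydroxyl (O6, the future ketone oxygen) and touches no stereocentre.

Step 2
Reactants: 2 (1S,4R)-4-(tert-butyldimethylsilyloxy)cyclopent-2-en-1-yl acetate
Product: 3 (1S,4R)-4-(tert-butyldimethylsilyloxy)cyclopent-2-en-1-ol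
Conditions: K2CO3 (cat.), MeOH, 0 °C → rt
Reagents that add atoms: none
Why: Base-catalysed transesterification removes the O3 acetate without affecting the silyl ether and frees the hydroxyl that serves as directing group.

Step 3
Reactants: 3 (1S,4R)-4-(tert-butyldimethylsilyloxy)cyclopent-2-en-1-ol
Product: 5 (1S,2S,3S,4R)-4-(tert-butyldimethylsilyloxy)cyclopentane-1,2,3-triol (all-cis), via osmate ester 4 (not isolated)
Conditions: OsO4 (1.05 equiv), TMEDA (1.1 equiv), CH2Cl2, −78 °C; then sat. aq. Na2SO3, THF, reflux
Reagents that add atoms: osmium tetroxide, O=[Os](=O)(=O)=O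
Why: In this hydrogen-bond-directed syn-dihydroxylation the O3–H binds an oxo ligand of the electron-rich OsO4·TMEDA complex, so the [3+2] addition should occur on the α face and set C4 and C5 cis to C3 against the steric bias, after which sulfite hydrolyses the chelated osmate ester.

Step 4
Reactants: 5 (1S,2S,3S,4R)-4-(tert-butyldimethylsilyloxy)cyclopentane-1,2,3-triol
Product: 6 all-cis 6-O-TBS-3,4-O-isopropylidenecyclopentane-3,4,5,6-tetrol (free 5α-OH)
Conditions: 2,2-dimethoxypropane, PPTS (cat.), acetone, rt
Reagents that add atoms: 2,2-dimethoxypropane, COC(C)(C)OC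
Why: Acid-catalysed transketalisation under equilibrating conditions should put the dioxolane on O3/O4, because an O4/O5 ketal would hold two endo neighbours (O3–H and the bulky O6 silyl ether) on the concave face of the bicyclo[3.3.0] system and because O3, next to the C2 methylene, is also the most accessible hydroxyl.

Step 5
Reactants: 6 all-cis 6-O-TBS-3,4-O-isopropylidenecyclopentane-3,4,5,6-tetrol; 7 benzoyl chloride
Product: 8 all-cis 5-O-benzoyl-6-O-TBS-3,4-O-isopropylidenecyclopentane-3,4,5,6-tetrol
Conditions: BzCl, pyridine, DMAP (cat.), CH2Cl2, 0 °C → rt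
Reagents that add atoms: benzoyl chloride 7, O=C(Cl)c1ccccc1
Why: DMAP-catalysed acylation of the single remaining hydroxyl places on O5 the electron-withdrawing acyloxy group that steers the later migration, with no regiochemical choice left.

Step 6
Reactants: 8 all-cis 5-O-benzoyl-6-O-TBS-3,4-O-isopropylidenecyclopentane-3,4,5,6-tetrol
Product: 9 all-cis 5-benzoyloxy-3,4-(isopropylidenedioxy)cyclopentan-6-ol
Conditions: HF·pyridine, pyridine, THF, 0 °C → rt
Reagents that add atoms: none
Why: Fluoride-mediated desilylation under weakly acidic, alkoxide-free conditions avoids O5→O6 benzoyl migration and leaves the ketal intact.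

Step 7
Reactants: 9 all-cis 5-benzoyloxy-3,4-(isopropylidenedioxy)cyclopentan-6-ol
Product: 10 all-cis 2-benzoyloxy-3,4-(isopropylidenedioxy)cyclopentanone (C6 ketone; 3α,4α,5α)
Conditions: Dess–Martin periodinane, CH2Cl2, 0 °C → rt
Reagents that add atoms: none
Why: The Dess–Martin oxidation runs under neutral to weakly acidic conditions, so the β-alkoxy α-acyloxy ketone should form without E1cB loss of O3 or epimerisation at C5.

Step 8
Reactants: 10 all-cis 2-benzoyloxy-3,4-(isopropylidenedioxy)cyclopentanone; 11 tert-butyl diazoacetate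
Product: 13 tert-butyl 5α-benzoyloxy-6-hydroxy-3α,4α-(isopropylidenedioxy)cyclohex-1(6)-ene-1-carboxylate (enol form of the C6 β-keto ester), via diazonium betaine 12 (not isolated)
Conditions: 11 (1.5 equiv), BF3·OEt2 (1.2 equiv), Et2O, −30 → 0 °C
Reagents that add atoms: tert-butyl diazoacetate 11, CC(C)(C)OC(=O)C=[N+]=[N-]
Why: BF3 activates the C6 carbonyl, the nucleophilic diazo carbon of 11 adds from the convex β face to give betaine 12, and the C6–C2 bond, aligned anti to the C–N2+ bond, shifts to that carbon as N2 leaves, so C1 (already carrying C7) ends up between C6 and C2. This is the Lewis-acid-promoted diazoacetate homologation of cyclic ketones (Büchner–Curtius–Schlotterbeck or Tiffeneau–Demjanov type), established for five- and six-membered ketones, including substrates with acid-sensitive tert-butyl carbamates at comparable temperatures. The six-membered ring is not closed by cyclisation but arises by ring enlargement, a 1,2-alkyl shift that replaces the C2–C6 bond of ring A by the C2–C1–C6 unit. No lasting stereocentre is created: C6 returns to sp2, C1 is levelled by enolisation of the β-keto ester, and C3, C4 and C5 are spectators. The step needs C2 and not C5 to migrate, and C5 is both more substituted and directly bonded to the electron-withdrawing benzoyloxy group, the same bias by which α-halo and α-branched ketones migrate through their unsubstituted carbon. The C5 configuration is protected by the base-free low-temperature medium and by enolisation of the product toward C1, and the chelated enol is inert to a second homologation.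

Step 9
Reactants: 13 tert-butyl 5α-benzoyloxy-6-hydroxy-3α,4α-(isopropylidenedioxy)cyclohex-1(6)-ene-1-carboxylate
Product: 16 tert-butyl 5α-benzoyloxy-3α,4α-(isopropylidenedioxy)-6-oxocyclohex-1-ene-1-carboxylate, via C1 phenylselenide 14 (not isolated), via selenoxide 15 (not isolated)
Conditions: PhSeCl, pyridine, CH2Cl2, 0 °C; cold aq. citric acid wash; then 30% H2O2 (excess), CH2Cl2, 0 °C; crude product used at once
Reagents that add atoms: none
Why: Electrophilic α-selenenylation of the enolised β-keto ester at C1 followed by selenoxide syn-elimination, which can only use a C2 hydrogen because C6 and C7 carry none, should install C1=C2 under base-free conditions once the pyridine is washed out.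

Step 10
Reactants: 16 tert-butyl 5α-benzoyloxy-3α,4α-(isopropylidenedioxy)-6-oxocyclohex-1-ene-1-carboxylate
Product: 17 tert-butyl 5α-benzoyloxy-6α-hydroxy-3α,4α-(isopropylidenedioxy)cyclohex-1-ene-1-carboxylate
Conditions: CeCl3·7H2O, NaBH4, MeOH, −78 °C; AcOH quench
Reagents that add atoms: none
Why: In the Luche reduction the hard cerium-modified borohydride should attack the ketone 1,2 rather than the doubly activated C2, and from the β face opposite the O5 benzoate and the ketal, which sets the C6 hydroxyl cis to O5.

Step 11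
Reactants: 17 tert-butyl 5α-benzoyloxy-6α-hydroxy-3α,4α-(isopropylidenedioxy)cyclohex-1-ene-1-carboxylate
Product: 18 tert-butyl 5α-benzoyloxy-3α,4α-(isopropylidenedioxy)-6α-(triethylsilyloxy)cyclohex-1-ene-1-carboxylate
Conditions: TESOTf, 2,6-lutidine, CH2Cl2, −78 °C
Reagents that add atoms: triethylsilyl trifluoromethanesulfonate, CC[Si](CC)(CC)OS(=O)(=O)C(F)(F)F
Why: Silyl triflate silylation with a hindered non-nucleophilic base masks O6 before benzoyl migration can set in and is too cold and brief to attack the tert-butyl ester or the ketal.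

Step 12
Reactants: 18 tert-butyl 5α-benzoyloxy-3α,4α-(isopropylidenedioxy)-6α-(triethylsilyloxy)cyclohex-1-ene-1-carboxylate
Product: 19 [5α-hydroxy-3α,4α-(isopropylidenedioxy)-6α-(triethylsilyloxy)cyclohex-1-en-1-yl]methanol
Conditions: iBu2AlH (6 equiv), CH2Cl2, −78 → −40 °C; aq. potassium sodium tartrate
Reagents that add atoms: none
Why: Exhaustive iBu2AlH ester reduction turns the conjugated tert-butyl ester into the allylic C7 alcohol and deliberately removes the O5 benzoate, whose migration-directing role is over, so no ester-versus-ester chemoselectivity is required while silyl ether, ketal and alkene stay inert at this temperature.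

Step 13
Reactants: 19 [5α-hydroxy-3α,4α-(isopropylidenedioxy)-6α-(triethylsilyloxy)cyclohex-1-en-1-yl]methanol; 7 benzoyl chloride
Product: 20 [5α-benzoyloxy-3α,4α-(isopropylidenedioxy)-6α-(triethylsilyloxy)cyclohex-1-en-1-yl]methyl benzoate
Conditions: BzCl (3 equiv), pyridine, DMAP (cat.), CH2Cl2, 0 °C → rt
Reagents that add atoms: benzoyl chloride 7, O=C(Cl)c1ccccc1
Why: With O3/O4 in the ketal and O6 silylated, O5 and O7 are the only hydroxyls, so DMAP-catalysed double acylation gives the required benzoate pattern without a selectivity problem.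

Step 14
Reactants: 20 [5α-benzoyloxy-3α,4α-(isopropylidenedioxy)-6α-(triethylsilyloxy)cyclohex-1-en-1-yl]methyl benzoate
Product: 21 [(3S,4S,5R,6R)-5-benzoyloxy-3,4,6-trihydroxycyclohex-1-en-1-yl]methyl benzoate (target)
Conditions: TFA–H2O (9:1), CH2Cl2, 0 °C
Reagents that add atoms: none
Why: Aqueous acid hydrolysis should cleave the cis-fused ketal and the triethylsilyl ether in one operation under conditions where benzoates are neither cleaved nor prone to migrate, and no stereocentre is involved.

**Compound list**
1 | (1R,4S)-cis-4-acetoxycyclopent-2-en-1-ol | CC(=O)O[C@@H]1C=C[C@H](O)C1 | starting material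
2 | (1S,4R)-4-(tert-butyldimethylsilyloxy)cyclopent-2-en-1-yl acetate | CC(=O)O[C@@H]1C=C[C@H](O[Si](C)(C)C(C)(C)C)C1 | intermediate
3 | (1S,4R)-4-(tert-butyldimethylsilyloxy)cyclopent-2-en-1-ol | O[C@@H]1C=C[C@H](O[Si](C)(C)C(C)(C)C)C1 | intermediate
4 | TMEDA-chelated cyclic 4α,5α-osmate ester (hexavalent osmium), not isolated | CC(C)(C)[Si](C)(C)O[C@@H]1C[C@H](O)[C@@H]2O[Os-2]3(=O)(=O)([N+](C)(C)CC[N+]3(C)C)O[C@H]12 | intermediate
5 | (1S,2S,3S,4R)-4-(tert-butyldimethylsilyloxy)cyclopentane-1,2,3-triol (all-cis) | CC(C)(C)[Si](C)(C)O[C@@H]1C[C@H](O)[C@H](O)[C@@H]1O | intermediate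
6 | all-cis 6-O-TBS-3,4-O-isopropylidenecyclopentane-3,4,5,6-tetrol (free 5α-OH) | CC(C)(C)[Si](C)(C)O[C@@H]1C[C@@H]2OC(C)(C)O[C@@H]2[C@@H]1O | intermediate
7 | benzoyl chloride | O=C(Cl)c1ccccc1 | starting material
8 | all-cis 5-O-benzoyl-6-O-TBS-3,4-O-isopropylidenecyclopentane-3,4,5,6-tetrol | CC(C)(C)[Si](C)(C)O[C@@H]1C[C@@H]2OC(C)(C)O[C@@H]2[C@@H]1OC(=O)c1ccccc1 | intermediate
9 | all-cis 5-benzoyloxy-3,4-(isopropylidenedioxy)cyclopentan-6-ol | O[C@@H]1C[C@@H]2OC(C)(C)O[C@@H]2[C@@H]1OC(=O)c1ccccc1 | intermediate
10 | all-cis 2-benzoyloxy-3,4-(isopropylidenedioxy)cyclopentanone | O=C1C[C@@H]2OC(C)(C)O[C@@H]2[C@@H]1OC(=O)c1ccccc1 | intermediate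
11 | tert-butyl diazoacetate | CC(C)(C)OC(=O)C=[N+]=[N-] | starting material
12 | BF3-bound diazonium betaine (C6 alkoxide α, C1 configuration undefined), not isolated | CC(C)(C)OC(=O)C([N+]#N)[C@@]1(O[B-](F)(F)F)C[C@@H]2OC(C)(C)O[C@@H]2[C@@H]1OC(=O)c1ccccc1 | intermediate
13 | tert-butyl 5α-benzoyloxy-6-hydroxy-3α,4α-(isopropylidenedioxy)cyclohex-1(6)-ene-1-carboxylate (enol of the β-keto ester) | CC(C)(C)OC(=O)C1=C(O)[C@@H](OC(=O)c2ccccc2)[C@H]2OC(C)(C)O[C@H]2C1 | intermediate
14 | C1 phenylselenide of the β-keto ester (PhSe expected on the β face), not isolated | CC(C)(C)OC(=O)[C@]1([Se]c3ccccc3)C[C@@H]2OC(C)(C)O[C@@H]2[C@H](OC(=O)c2ccccc2)C1=O | intermediate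
15 | corresponding selenoxide (selenium configuration undefined), not isolated | CC(C)(C)OC(=O)[C@]1([Se](=O)c3ccccc3)C[C@@H]2OC(C)(C)O[C@@H]2[C@H](OC(=O)c2ccccc2)C1=O | intermediate
16 | tert-butyl 5α-benzoyloxy-3α,4α-(isopropylidenedioxy)-6-oxocyclohex-1-ene-1-carboxylate | CC(C)(C)OC(=O)C1=C[C@@H]2OC(C)(C)O[C@@H]2[C@H](OC(=O)c2ccccc2)C1=O | intermediate
17 | tert-butyl 5α-benzoyloxy-6α-hydroxy-3α,4α-(isopropylidenedioxy)cyclohex-1-ene-1-carboxylate | CC(C)(C)OC(=O)C1=C[C@@H]2OC(C)(C)O[C@@H]2[C@H](OC(=O)c2ccccc2)[C@@H]1O | intermediate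
18 | tert-butyl 5α-benzoyloxy-3α,4α-(isopropylidenedioxy)-6α-(triethylsilyloxy)cyclohex-1-ene-1-carboxylate | CC(C)(C)OC(=O)C1=C[C@@H]2OC(C)(C)O[C@@H]2[C@H](OC(=O)c2ccccc2)[C@@H]1O[Si](CC)(CC)CC | intermediate
19 | [5α-hydroxy-3α,4α-(isopropylidenedioxy)-6α-(triethylsilyloxy)cyclohex-1-en-1-yl]methanol | OCC1=C[C@@H]2OC(C)(C)O[C@@H]2[C@H](O)[C@@H]1O[Si](CC)(CC)CC | intermediate
20 | [5α-benzoyloxy-3α,4α-(isopropylidenedioxy)-6α-(triethylsilyloxy)cyclohex-1-en-1-yl]methyl benzoate | O=C(OCC1=C[C@@H]2OC(C)(C)O[C@@H]2[C@H](OC(=O)c2ccccc2)[C@@H]1O[Si](CC)(CC)CC)c1ccccc1 | intermediate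
21 | [(3S,4S,5R,6R)-5-benzoyloxy-3,4,6-trihydroxycyclohex-1-en-1-yl]methyl benzoate | O=C(OCC1=C[C@H](O)[C@H](O)[C@H](OC(=O)c2ccccc2)[C@@H]1O)c1ccccc1 | target

Total step count: 14. Longest linear sequence: 14 steps (from 1).

**Steps most likely to fail**

Step 8 (key step). Several things may go wrong:
- a competing shift of C5;
- collapse of the betaine to a spiro-epoxide instead of migration;
- capture of the diazonium carbon by the benzoate carbonyl;
- Lewis-acid-induced opening of the ketal with β-elimination of O3.

The fallback sets out from 10 and comes back at 13. It makes the C1–C6 bond and the 1,2-shift in two separate operations that use no Lewis acid. tert-Butyl diazoacetate 11 is lithiated (LDA, THF, −78 °C) and added to 10 from the β face, with an acetic acid quench at −78 °C, to give the α-diazo-β-hydroxy ester F1. Catalytic Rh2(OAc)4 in CH2Cl2 at room temperature then expels N2. The electrophilic rhodium carbenoid should trigger migration of the more electron-rich C2 methylene and deliver 13 under neutral conditions.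

Step 9. The doubly activated enone may dienolise at C3–H and lose O4 and the benzoate (aromatisation). It may also add water or peroxide at C2 before it can be reduced. The fallback sets out from 14, isolated this time, and comes back at 17, so it also bypasses step 10. The C6 ketone is reduced while C1 is still quaternary (NaBH4, CeCl3·7H2O, MeOH, −78 °C) to give the β-hydroxy selenide F2. Oxidation (H2O2, CH2Cl2, 0 °C) gives the hydroxy selenoxide F3. Its syn-elimination should run away from the carbinol carbon toward the C2 hydrogen, as is the rule for β-hydroxy selenoxides, and give the allylic alcohol 17 without the enone ever being formed.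

Step 3. Poor facial selectivity is the risk, because osmylation on the open β face may outrun the hydrogen-bonded delivery on the α face, which is crowded by the silyl ether. The fallback sets out from 3 and comes back at 5. The α-oxygen is delivered from a covalently bound metal alkoxide by hydroxyl-directed epoxidation (VO(acac)2 cat., tBuOOH, CH2Cl2, 0 °C), which gives the all-cis epoxy alcohol F4. Catalytic CO2 insertion (CO2 20 bar, ZnBr2 and Bu4NI cat., 80 °C) proceeds by double inversion. Iodide opens the epoxide from the free β face and the carbonate oxygen closes again from the α face, so the cis-fused cyclic carbonate F5 forms with net retention at C4 and C5. Methanolysis (K2CO3 cat., MeOH) releases triol 5.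

**Further compounds**
F1 | step 8 | tert-butyl 2-diazo-2-[5α-benzoyloxy-6α-hydroxy-3α,4α-(isopropylidenedioxy)cyclopent-6-yl]acetate | CC(C)(C)OC(=O)C(=[N+]=[N-])[C@@]1(O)C[C@@H]2OC(C)(C)O[C@@H]2[C@@H]1OC(=O)c1ccccc1
F2 | step 9 | tert-butyl 5α-benzoyloxy-6α-hydroxy-3α,4α-(isopropylidenedioxy)-1β-(phenylselanyl)cyclohexane-1-carboxylate | CC(C)(C)OC(=O)[C@]1([Se]c3ccccc3)C[C@@H]2OC(C)(C)O[C@@H]2[C@H](OC(=O)c2ccccc2)[C@@H]1O
F3 | step 9 | selenoxide of F2 (selenium configuration undefined) | CC(C)(C)OC(=O)[C@]1([Se](=O)c3ccccc3)C[C@@H]2OC(C)(C)O[C@@H]2[C@H](OC(=O)c2ccccc2)[C@@H]1O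
F4 | step 3 | all-cis 4α,5α-epoxy-6α-(tert-butyldimethylsilyloxy)cyclopentan-3α-ol | CC(C)(C)[Si](C)(C)O[C@@H]1C[C@H](O)[C@@H]2O[C@H]12
F5 | step 3 | all-cis 4,5-O-carbonyl-6-O-TBS-cyclopentane-3,4,5,6-tetrol (cyclic carbonate) | CC(C)(C)[Si](C)(C)O[C@@H]1C[C@H](O)[C@@H]2OC(=O)O[C@H]12
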